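## Retrosynthetic overview

- The route rests on the pyranone ring C: O1 is bonded to C2, and C2 is the former carboxyl carbon of ring B. An aryl ester between the ring A phenol and the ring B acid therefore already holds O1–C2, and only C2=C3 is missing.
- C2=C3 is the last skeletal bond made, by intramolecular Wittig olefination of that ester with a phenacylidene phosphorane on ring A. Ring C is the only ring formed; rings A, B and D are bought as benzenes.
- The ring B acid comes from methyl syringate: O-alkylation with a chloroacetyl oxazolidinone, Evans syn-aldol with 4-(benzyloxy)benzaldehyde (fixes the ether carbon), then Mitsunobu inversion of the benzylic carbinol (threo to erythro). This pair is preferred to a direct anti aldol because its sense of induction is secure.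
- The ring A partner is the 2-hydroxyphenacyl phosphonium salt from 2',4',6'-trihydroxyacetophenone and triphenylphosphine. The side-chain diol travels as two TBS ethers and the three phenols as benzyl ethers.
- Fluoride, then hydrogenolysis, free the two alcohols and the three phenols.

Key step: step 12

Remark: the side chain is read from the SMILES as erythro, (1S,2R) in the numbering of a 2-aryloxy-1-arylpropane-1,3-diol (C1 benzylic). The chloroacetylated (S)-benzyloxazolidinone of step 1 is taken as a purchasable reagent.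

## Route

Step 1
Reactants: 1 methyl syringate (methyl 4-hydroxy-3,5-dimethoxybenzoate); 2 (S)-4-benzyl-3-(chloroacetyl)-1,3-oxazolidin-2-one
Product: 3 methyl 4-{2-[(4S)-4-benzyl-2-oxo-1,3-oxazolidin-3-yl]-2-oxoethoxy}-3,5-dimethoxybenzoate
Conditions: K2CO3, NaI (cat.), acetone, 50 °C
Reagents that add atoms: none
Why: Williamson ether synthesis: the syringate phenoxide displaces the primary chloride next to the imide carbonyl (helped by in situ exchange to the iodide), and K2CO3 in acetone is too mild to open the oxazolidinone or to touch the stereocentre of the auxiliary.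

Step 2
Reactants: 3 aryloxyacetyl imide; 4 4-(benzyloxy)benzaldehyde
Product: 7 syn aldol adduct methyl 4-{[(2S,3R)-1-[(4S)-4-benzyl-2-oxo-1,3-oxazolidin-3-yl]-3-[4-(benzyloxy)phenyl]-3-hydroxy-1-oxopropan-2-yl]oxy}-3,5-dimethoxybenzoate, via boron enolate 5 (not isolated), via boron aldolate 6 (not isolated)
Conditions: Bu2BOTf, iPr2NEt, CH2Cl2, −78 to 0 °C; then 4, −78 to 0 °C; pH 7 buffer, MeOH, 30% H2O2, 0 °C
Reagents that add atoms: none
Why: Evans boron syn-aldol: soft enolisation gives the (Z)-boron enolate 5, which reacts through a chair Zimmerman–Traxler transition state with the oxazolidinone carbonyl turned away from the enolate oxygen, so that the aldehyde is taken up on the face opposite the benzyl group and the 2,3-syn (2S,3R) adduct should form, its C2 already having the spatial arrangement of the ether carbon of the target (the descriptor changes to R in step 3 only because the priorities change) and its C3 being the threo carbinol that step 5 inverts.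

Step 3
Reactants: 7 syn aldol adduct
Product: 8 threo diol methyl 4-{[(1R,2R)-1-[4-(benzyloxy)phenyl]-1,3-dihydroxypropan-2-yl]oxy}-3,5-dimethoxybenzoate
Conditions: NaBH4, THF/H2O, 0 °C to rt
Reagents that add atoms: none
Why: Hydride reduction of the activated imide carbonyl (reductive removal of the Evans auxiliary with NaBH4 in wet THF) gives the primary alcohol and frees the oxazolidinone, while the much less electrophilic methyl benzoate is left and neither stereocentre is involved.

Step 4
Reactants: 8 threo diol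
Product: 9 methyl 4-{[(1R,2R)-1-[4-(benzyloxy)phenyl]-3-[(tert-butyldimethylsilyl)oxy]-1-hydroxypropan-2-yl]oxy}-3,5-dimethoxybenzoate
Conditions: TBSCl, imidazole, CH2Cl2, 0 °C
Reagents that add atoms: tert-butyldimethylsilyl chloride, CC(C)(C)[Si](C)(C)Cl
Why: Silyl ether formation with TBSCl/imidazole at low temperature is selective for the unhindered primary hydroxyl over the secondary benzylic one that sits next to the bulky aryloxy group.

Step 5
Reactants: 9 primary silyl ether with free threo benzylic alcohol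
Product: 10 (1S,2R)-1-[4-(benzyloxy)phenyl]-3-[(tert-butyldimethylsilyl)oxy]-2-[2,6-dimethoxy-4-(methoxycarbonyl)phenoxy]propyl 4-nitrobenzoate
Conditions: 4-O2NC6H4CO2H, PPh3, DIAD, toluene, −20 °C to rt
Reagents that add atoms: 4-nitrobenzoic acid, OC(=O)c1ccc(cc1)[N+](=O)[O-]
Why: Mitsunobu reaction: the benzylic oxyphosphonium ion is displaced by 4-nitrobenzoate in an SN2 step with inversion, which turns the (1R) threo carbinol into the (1S) erythro centre, and the non-polar solvent, the low temperature and the electron-withdrawing neighbouring aryloxy group work against ionisation of the benzylic position.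

Step 6
Reactants: 10 erythro 4-nitrobenzoate
Product: 11 4-{[(1S,2R)-1-[4-(benzyloxy)phenyl]-3-[(tert-butyldimethylsilyl)oxy]-1-hydroxypropan-2-yl]oxy}-3,5-dimethoxybenzoic acid
Conditions: LiOH·H2O, THF/MeOH/H2O, rt to 40 °C; then 0.5 M HCl, 0 °C, to pH 4
Reagents that add atoms: lithium hydroxide, [Li+].[OH-]
Why: Saponification by acyl–oxygen cleavage removes the 4-nitrobenzoate without breaking the C1–O bond, so the (1S) configuration is kept, and hydrolyses the methyl benzoate in the same pot; a silyl shift between the two side-chain oxygens under base would not matter since step 7 silylates whichever hydroxyl is free.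

Step 7
Reactants: 11 hydroxy acid
Product: 13 4-{[(1S,2R)-1-[4-(benzyloxy)phenyl]-1,3-bis[(tert-butyldimethylsilyl)oxy]propan-2-yl]oxy}-3,5-dimethoxybenzoic acid, via silyl ester 12 (not isolated)
Conditions: TBSOTf, 2,6-lutidine, CH2Cl2, 0 °C; then K2CO3, THF/MeOH/H2O, rt; 0.5 M HCl, 0 °C, to pH 4
Reagents that add atoms: tert-butyldimethylsilyl triflate, CC(C)(C)[Si](C)(C)OS(=O)(=O)C(F)(F)F
Why: Silylation with TBSOTf/2,6-lutidine is strong enough for the hindered secondary benzylic hydroxyl and also converts the carboxyl group into silyl ester 12, which alone is cleaved by K2CO3 in aqueous methanol because a silyl ester is far more labile than a silyl ether.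

Step 8
Reactants: 14 2',4',6'-trihydroxyacetophenone
Product: 15 1-[2,4-bis(benzyloxy)-6-hydroxyphenyl]ethanone
Conditions: BnBr (2 equiv), K2CO3, DMF, rt
Reagents that add atoms: benzyl bromide, BrCc1ccccc1
Why: Williamson benzylation with two equivalents of benzyl bromide should stop at the dibenzyl ether because the last hydroxyl is tied up in a strong hydrogen bond to the acetyl carbonyl and is the least nucleophilic of the three.

Step 9
Reactants: 15 dibenzylated acetophenone
Product: 16 1-[2,4-bis(benzyloxy)-6-hydroxyphenyl]-2-bromoethanone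
Conditions: CuBr2, EtOAc/CHCl3, reflux
Reagents that add atoms: copper dibromide, Br[Cu]Br
Why: α-Bromination of the methyl ketone with CuBr2 goes through the copper-bound enol and, unlike Br2, brominates the side chain of hydroxy- and alkoxyacetophenones in preference to the electron-rich ring.

Step 10
Reactants: 16 phenacyl bromide; 17 triphenylphosphine
Product: 18 {2-[2,4-bis(benzyloxy)-6-hydroxyphenyl]-2-oxoethyl}triphenylphosphonium bromide
Conditions: toluene, rt
Reagents that add atoms: none
Why: SN2 quaternisation of PPh3 by the primary phenacyl bromide gives the phosphonium salt, and because no base is present the ortho phenol cannot close to the benzofuran-3-one.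

Step 11
Reactants: 13 ring B acid; 18 phosphonium bromide
Product: 21 ester ylide 3,5-bis(benzyloxy)-2-[(triphenylphosphoranylidene)acetyl]phenyl 4-{[(1S,2R)-1-[4-(benzyloxy)phenyl]-1,3-bis[(tert-butyldimethylsilyl)oxy]propan-2-yl]oxy}-3,5-dimethoxybenzoate, via acid chloride 19 (not isolated), via ester phosphonium bromide 20 (not isolated)
Conditions: 1-chloro-N,N,2-trimethylprop-1-en-1-amine, CH2Cl2, 0 °C; then 18, pyridine, 0 °C to rt; cold aq. Na2CO3 wash
Reagents that add atoms: none
Why: Acid chloride formation under neutral conditions (Ghosez reagent, no HCl, so the silyl ethers survive) is followed by pyridine-mediated acylation of the phenol while the phosphorus still sits in its salt form, pyridine being too weak a base to turn much of the phenacylphosphonium into ylide, so that oxygen and not the ylide carbon is acylated (an acyl group that does reach the enolate oxygen of the little ylide present is an activated vinyl ester and is passed on to the neighbouring phenol), and the cold carbonate wash then frees the stabilised ylide.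

Step 12
Reactants: 21 ester ylide
Product: 22 5,7-bis(benzyloxy)-2-(4-{[(1S,2R)-1-[4-(benzyloxy)phenyl]-1,3-bis[(tert-butyldimethylsilyl)oxy]propan-2-yl]oxy}-3,5-dimethoxyphenyl)-4H-chromen-4-one
Conditions: toluene, 110 °C
Reagents that add atoms: none
Why: The carbanionic ylide carbon (future C3) adds to the carbonyl carbon of the neighbouring aryl ester (future C2), and the oxaphosphetane so formed loses Ph3PO to leave the C2=C3 bond. This is an intramolecular Wittig olefination of an ester, the reaction type by which O-acyl (2-hydroxyphenacylidene)phosphoranes are known to give chromones and flavones. Ring C closes in the 6-exo-trig mode, the ester C=O lying outside the new ring made of C3, C4, C4a, C8a, O1 and C2. No stereocentre is formed, and the two existing ones sit in the side chain, away from the reacting atoms, and meet only hot neutral toluene. The selectivity needed is olefination instead of acyl transfer from oxygen to carbon, and the substrate secures it because a phenoxide expelled from the betaine stays tethered and re-adds to the same carbonyl, so that only the loss of Ph3PO is irreversible. The phenolic ester is electrophilic enough for a stabilised ylide, and the ring B carbonyl has no ortho substituent to hinder the approach.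

Step 13
Reactants: 22 protected flavone
Product: 23 5,7-bis(benzyloxy)-2-(4-{[(1S,2R)-1-[4-(benzyloxy)phenyl]-1,3-dihydroxypropan-2-yl]oxy}-3,5-dimethoxyphenyl)-4H-chromen-4-one
Conditions: TBAF, AcOH, THF, rt
Reagents that add atoms: none
Why: Fluoride-induced desilylation with acetic acid-buffered TBAF cleaves both Si–O bonds at silicon, so the benzylic C–O bond and its configuration, the benzyl ethers and the chromone are not touched.

Step 14
Reactants: 23 tri-O-benzyl diol
Product: 24 5,7-dihydroxy-2-(4-{[(1S,2R)-1,3-dihydroxy-1-(4-hydroxyphenyl)propan-2-yl]oxy}-3,5-dimethoxyphenyl)-4H-chromen-4-one (target)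
Conditions: H2 (1 atm), Pd/C (10% Pd on carbon), THF/MeOH, rt
Reagents that add atoms: none
Why: Catalytic hydrogenolysis over Pd/C cleaves the three aryl benzyl ethers under neutral conditions, under which the secondary benzylic alcohol and the C2=C3 bond of the chromone are reduced much more slowly, so the reaction is stopped as soon as the last benzyl group has gone.

## Compound list

1 | methyl syringate (methyl 4-hydroxy-3,5-dimethoxybenzoate) | COC(=O)c1cc(OC)c(O)c(OC)c1 | starting material
2 | (S)-4-benzyl-3-(chloroacetyl)-1,3-oxazolidin-2-one | O=C(CCl)N1[C@@H](Cc2ccccc2)COC1=O | starting material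
3 | methyl 4-{2-[(4S)-4-benzyl-2-oxo-1,3-oxazolidin-3-yl]-2-oxoethoxy}-3,5-dimethoxybenzoate | COC(=O)c1cc(OC)c(OCC(=O)N2[C@@H](Cc3ccccc3)COC2=O)c(OC)c1 | intermediate
4 | 4-(benzyloxy)benzaldehyde | O=Cc1ccc(OCc2ccccc2)cc1 | starting material
5 | (Z)-dibutylboron enolate of 3 (aryloxy and boryloxy groups cis) | COC(=O)c1cc(OC)c(O/C=C(\OB(CCCC)CCCC)N2[C@@H](Cc3ccccc3)COC2=O)c(OC)c1 | intermediate
6 | dibutylboron aldolate of 7 | COC(=O)c1cc(OC)c(O[C@H](C(=O)N2[C@@H](Cc3ccccc3)COC2=O)[C@H](OB(CCCC)CCCC)c2ccc(OCc3ccccc3)cc2)c(OC)c1 | intermediate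
7 | methyl 4-{[(2S,3R)-1-[(4S)-4-benzyl-2-oxo-1,3-oxazolidin-3-yl]-3-[4-(benzyloxy)phenyl]-3-hydroxy-1-oxopropan-2-yl]oxy}-3,5-dimethoxybenzoate (syn aldol) | COC(=O)c1cc(OC)c(O[C@H](C(=O)N2[C@@H](Cc3ccccc3)COC2=O)[C@H](O)c2ccc(OCc3ccccc3)cc2)c(OC)c1 | intermediate
8 | methyl 4-{[(1R,2R)-1-[4-(benzyloxy)phenyl]-1,3-dihydroxypropan-2-yl]oxy}-3,5-dimethoxybenzoate (threo diol) | COC(=O)c1cc(OC)c(O[C@H](CO)[C@H](O)c2ccc(OCc3ccccc3)cc2)c(OC)c1 | intermediate
9 | methyl 4-{[(1R,2R)-1-[4-(benzyloxy)phenyl]-3-[(tert-butyldimethylsilyl)oxy]-1-hydroxypropan-2-yl]oxy}-3,5-dimethoxybenzoate | COC(=O)c1cc(OC)c(O[C@H](CO[Si](C)(C)C(C)(C)C)[C@H](O)c2ccc(OCc3ccccc3)cc2)c(OC)c1 | intermediate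
10 | (1S,2R)-1-[4-(benzyloxy)phenyl]-3-[(tert-butyldimethylsilyl)oxy]-2-[2,6-dimethoxy-4-(methoxycarbonyl)phenoxy]propyl 4-nitrobenzoate | COC(=O)c1cc(OC)c(O[C@H](CO[Si](C)(C)C(C)(C)C)[C@@H](OC(=O)c2ccc(cc2)[N+](=O)[O-])c2ccc(OCc3ccccc3)cc2)c(OC)c1 | intermediate
11 | 4-{[(1S,2R)-1-[4-(benzyloxy)phenyl]-3-[(tert-butyldimethylsilyl)oxy]-1-hydroxypropan-2-yl]oxy}-3,5-dimethoxybenzoic acid | OC(=O)c1cc(OC)c(O[C@H](CO[Si](C)(C)C(C)(C)C)[C@@H](O)c2ccc(OCc3ccccc3)cc2)c(OC)c1 | intermediate
12 | tert-butyldimethylsilyl ester of 13 | CC(C)(C)[Si](C)(C)OC(=O)c1cc(OC)c(O[C@H](CO[Si](C)(C)C(C)(C)C)[C@@H](O[Si](C)(C)C(C)(C)C)c2ccc(OCc3ccccc3)cc2)c(OC)c1 | intermediate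
13 | 4-{[(1S,2R)-1-[4-(benzyloxy)phenyl]-1,3-bis[(tert-butyldimethylsilyl)oxy]propan-2-yl]oxy}-3,5-dimethoxybenzoic acid | OC(=O)c1cc(OC)c(O[C@H](CO[Si](C)(C)C(C)(C)C)[C@@H](O[Si](C)(C)C(C)(C)C)c2ccc(OCc3ccccc3)cc2)c(OC)c1 | intermediate
14 | 2',4',6'-trihydroxyacetophenone | CC(=O)c1c(O)cc(O)cc1O | starting material
15 | 1-[2,4-bis(benzyloxy)-6-hydroxyphenyl]ethanone | CC(=O)c1c(O)cc(OCc2ccccc2)cc1OCc1ccccc1 | intermediate
16 | 1-[2,4-bis(benzyloxy)-6-hydroxyphenyl]-2-bromoethanone | O=C(CBr)c1c(O)cc(OCc2ccccc2)cc1OCc1ccccc1 | intermediate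
17 | triphenylphosphine | c1ccc(cc1)P(c1ccccc1)c1ccccc1 | starting material
18 | {2-[2,4-bis(benzyloxy)-6-hydroxyphenyl]-2-oxoethyl}triphenylphosphonium bromide | O=C(C[P+](c1ccccc1)(c1ccccc1)c1ccccc1)c1c(O)cc(OCc2ccccc2)cc1OCc1ccccc1.[Br-] | intermediate
19 | acid chloride of 13 | ClC(=O)c1cc(OC)c(O[C@H](CO[Si](C)(C)C(C)(C)C)[C@@H](O[Si](C)(C)C(C)(C)C)c2ccc(OCc3ccccc3)cc2)c(OC)c1 | intermediate
20 | phosphonium bromide 18 acylated on the phenol oxygen by the acyl group of 13 | O=C(C[P+](c1ccccc1)(c1ccccc1)c1ccccc1)c1c(OCc2ccccc2)cc(OCc2ccccc2)cc1OC(=O)c1cc(OC)c(O[C@H](CO[Si](C)(C)C(C)(C)C)[C@@H](O[Si](C)(C)C(C)(C)C)c2ccc(OCc3ccccc3)cc2)c(OC)c1.[Br-] | intermediate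
21 | 3,5-bis(benzyloxy)-2-[(triphenylphosphoranylidene)acetyl]phenyl 4-{[(1S,2R)-1-[4-(benzyloxy)phenyl]-1,3-bis[(tert-butyldimethylsilyl)oxy]propan-2-yl]oxy}-3,5-dimethoxybenzoate (key-step precursor) | O=C(C=P(c1ccccc1)(c1ccccc1)c1ccccc1)c1c(OCc2ccccc2)cc(OCc2ccccc2)cc1OC(=O)c1cc(OC)c(O[C@H](CO[Si](C)(C)C(C)(C)C)[C@@H](O[Si](C)(C)C(C)(C)C)c2ccc(OCc3ccccc3)cc2)c(OC)c1 | intermediate
22 | 5,7-bis(benzyloxy)-2-(4-{[(1S,2R)-1-[4-(benzyloxy)phenyl]-1,3-bis[(tert-butyldimethylsilyl)oxy]propan-2-yl]oxy}-3,5-dimethoxyphenyl)-4H-chromen-4-one (key-step product) | COc1cc(-c2cc(=O)c3c(OCc4ccccc4)cc(OCc4ccccc4)cc3o2)cc(OC)c1O[C@H](CO[Si](C)(C)C(C)(C)C)[C@@H](O[Si](C)(C)C(C)(C)C)c1ccc(OCc2ccccc2)cc1 | intermediate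
23 | 5,7-bis(benzyloxy)-2-(4-{[(1S,2R)-1-[4-(benzyloxy)phenyl]-1,3-dihydroxypropan-2-yl]oxy}-3,5-dimethoxyphenyl)-4H-chromen-4-one | COc1cc(-c2cc(=O)c3c(OCc4ccccc4)cc(OCc4ccccc4)cc3o2)cc(OC)c1O[C@H](CO)[C@@H](O)c1ccc(OCc2ccccc2)cc1 | intermediate
24 | 5,7-dihydroxy-2-(4-{[(1S,2R)-1,3-dihydroxy-1-(4-hydroxyphenyl)propan-2-yl]oxy}-3,5-dimethoxyphenyl)-4H-chromen-4-one | COc1cc(-c2cc(=O)c3c(O)cc(O)cc3o2)cc(OC)c1O[C@H](CO)[C@@H](O)c1ccc(O)cc1 | target

## Step count and risks

Total step count: 14. Longest linear sequence: 11 steps (steps 1 to 7 and 11 to 14). Steps 8 to 10 are the three-step branch to the ring A salt.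

The three steps most likely to fail:

Step 12 (key step). The aroyl group may move from oxygen to the ylide carbon without the betaine going on to lose Ph3PO, or the ester carbonyl may be attacked so slowly that thermal decomposition outruns olefination. The fallback builds ring C by the classical acyl shift and cyclodehydration; it sets out from acid 13 and ketone 15 and comes back at 22. Acid 13 is esterified with the phenol of 15 (EDC·HCl, DMAP, CH2Cl2) to give the 2-acetyl-3,5-bis(benzyloxy)phenyl ester F1. LiN(SiMe3)2 in THF at −20 °C then moves the aroyl group from oxygen to the methyl carbon (Baker–Venkataraman rearrangement) to give the 1-(2-hydroxyaryl)-3-arylpropane-1,3-dione F2. Cyclodehydration in NaOAc-buffered AcOH at 80 °C forms O1–C2 and should give 22; a silyl group lost under these conditions does no harm, since step 13 removes both.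

Step 5. The oxyphosphonium ion may ionise at the electron-rich benzylic carbon, so that inversion is incomplete, or it may eliminate toward the enol ether. The fallback inverts the carbinol by oxidation and reduction; it sets out from 9 and comes back at 11. Dess–Martin periodinane with NaHCO3 in CH2Cl2 oxidises 9 to the α-aryloxy ketone F3. Zn(BH4)2 in Et2O at −30 °C then reduces the five-membered chelate between the carbonyl oxygen and the ether oxygen from the side of the small hydrogen (Cram chelate model) and should give the erythro alcohol, the methyl ester F4; any threo alcohol formed is 9 itself and is recycled. LiOH in aqueous THF/MeOH then gives 11.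

Step 9. Electrophilic bromination of the electron-rich ring may compete with that of the side chain, and the bromoketone may close onto the phenol once HBr has left. The fallback makes the enol derivative before bromination; it sets out from 15 and comes back at 16. TMSOTf and Et3N in CH2Cl2 turn 15 into the aryl silyl ether and silyl enol ether F5. NBS in THF at −78 °C brominates the enol ether carbon, which is far more nucleophilic than the ring, and a mildly acidic aqueous work-up cleaves the aryl silyl ether to give 16.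

Further compounds
F1 | step 12 | 2-acetyl-3,5-bis(benzyloxy)phenyl 4-{[(1S,2R)-1-[4-(benzyloxy)phenyl]-1,3-bis[(tert-butyldimethylsilyl)oxy]propan-2-yl]oxy}-3,5-dimethoxybenzoate | CC(=O)c1c(OCc2ccccc2)cc(OCc2ccccc2)cc1OC(=O)c1cc(OC)c(O[C@H](CO[Si](C)(C)C(C)(C)C)[C@@H](O[Si](C)(C)C(C)(C)C)c2ccc(OCc3ccccc3)cc2)c(OC)c1
F2 | step 12 | 1-[2,4-bis(benzyloxy)-6-hydroxyphenyl]-3-(4-{[(1S,2R)-1-[4-(benzyloxy)phenyl]-1,3-bis[(tert-butyldimethylsilyl)oxy]propan-2-yl]oxy}-3,5-dimethoxyphenyl)propane-1,3-dione | O=C(CC(=O)c1cc(OC)c(O[C@H](CO[Si](C)(C)C(C)(C)C)[C@@H](O[Si](C)(C)C(C)(C)C)c2ccc(OCc3ccccc3)cc2)c(OC)c1)c1c(O)cc(OCc2ccccc2)cc1OCc1ccccc1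
F3 | step 5 | methyl 4-{[(2R)-1-[4-(benzyloxy)phenyl]-3-[(tert-butyldimethylsilyl)oxy]-1-oxopropan-2-yl]oxy}-3,5-dimethoxybenzoate | COC(=O)c1cc(OC)c(O[C@H](CO[Si](C)(C)C(C)(C)C)C(=O)c2ccc(OCc3ccccc3)cc2)c(OC)c1
F4 | step 5 | methyl 4-{[(1S,2R)-1-[4-(benzyloxy)phenyl]-3-[(tert-butyldimethylsilyl)oxy]-1-hydroxypropan-2-yl]oxy}-3,5-dimethoxybenzoate | COC(=O)c1cc(OC)c(O[C@H](CO[Si](C)(C)C(C)(C)C)[C@@H](O)c2ccc(OCc3ccccc3)cc2)c(OC)c1
F5 | step 9 | {[1-(2,4-bis(benzyloxy)-6-[(trimethylsilyl)oxy]phenyl)ethenyl]oxy}trimethylsilane | C=C(O[Si](C)(C)C)c1c(O[Si](C)(C)C)cc(OCc2ccccc2)cc1OCc1ccccc1
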